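The bond to be made joins ring-A carbon C3′ to the geranyl CH2 (C1″). C3′ is the one ring carbon flanked by both oxygen-bearing carbons C2′ and C4′. In the acyl-free precursor 1-methoxy-3-(methoxymethoxy)benzene, the two ether oxygens jointly direct lithiation to exactly this carbon. The resulting aryllithium, under copper catalysis, displaces bromide from geranyl bromide at its primary carbon. One operation thus fixes the ring position of the side chain and carries the 2″E alkene through unchanged. The cinnamoyl arm is then attached by a second, MOM-directed lithiation and acylation with a Weinreb cinnamamide, and mild acid finally frees both phenols.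

Key step: step 2

Remark: the target has no stereocentre, so the stereochemical task reduces to the two E double bonds; compounds 3, 6 and 7 are taken as catalogue compounds.

Step 1
Reactants: 1 3-methoxyphenol
Product: 2 1-methoxy-3-(methoxymethoxy)benzene
Conditions: MOMCl, iPr2NEt, CH2Cl2, 0 °C → rt
Reagents that add atoms: chloromethyl methyl ether (MOMCl), COCCl
Why: O-alkylation of the phenol with the reactive α-chloro ether (MOM protection) should give the acetal that protects O2′ and later directs both lithiations.

Step 2
Reactants: 2 1-methoxy-3-(methoxymethoxy)benzene; 3 geranyl bromide [(2E)-1-bromo-3,7-dimethylocta-2,6-diene]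
Product: 5 2-[(2E)-3,7-dimethylocta-2,6-dien-1-yl]-1-methoxy-3-(methoxymethoxy)benzene, via 2-lithio arene 4 (not isolated)
Conditions: n-BuLi, THF, 0 °C → rt; CuI (10 mol %), −78 °C; then 3, −78 °C → rt
Reagents that add atoms: none
Why: n-BuLi, pre-coordinated by the MOM and methyl ether oxygens, removes the one ring proton that lies between them (complex-induced proximity plus combined inductive acidification), which should give aryllithium 4 as the only regioisomer. Transmetalation to an arylcopper(I) species then substitutes the bromide of 3 at the unhindered primary allylic carbon, which forms the aryl–CH2 bond. The closest known reaction type is directed ortho-metalation followed by copper-mediated allylation of the aryl anion with a prenyl-type halide. No ring is closed and no stereocentre is formed. The step needs three selectivities: site selectivity on the ring, secured by the two flanking oxygen donors; α over γ attack on the allyl unit, secured by the fully substituted γ carbon and the soft copper nucleophile; and retention of the E alkene, secured because substitution occurs at low temperature without a free allyl cation or a long-lived π-allyl complex.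

Step 3
Reactants: 6 4-(methoxymethoxy)benzaldehyde; 7 N-methoxy-N-methyl-2-(triphenyl-λ5-phosphanylidene)acetamide
Product: 8 (2E)-N-methoxy-3-[4-(methoxymethoxy)phenyl]-N-methylprop-2-enamide
Conditions: toluene, 80 °C
Reagents that add atoms: none
Why: Wittig olefination with an amide-stabilised ylide is reliably E-selective with aromatic aldehydes and should deliver the E-cinnamoyl Weinreb amide directly.

Step 4
Reactants: 5 2-[(2E)-3,7-dimethylocta-2,6-dien-1-yl]-1-methoxy-3-(methoxymethoxy)benzene; 8 (2E)-N-methoxy-3-[4-(methoxymethoxy)phenyl]-N-methylprop-2-enamide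
Product: 11 (2E)-1-{3-[(2E)-3,7-dimethylocta-2,6-dien-1-yl]-4-methoxy-2-(methoxymethoxy)phenyl}-3-[4-(methoxymethoxy)phenyl]prop-2-en-1-one, via aryllithium 9 (not isolated), via lithium hemiaminal 10 (not isolated)
Conditions: n-BuLi, TMEDA, Et2O, 0 °C; then 8 in THF, −78 → 0 °C; then H2O
Reagents that add atoms: none
Why: Directed ortho-metalation should occur at the only free carbon ortho to OMOM, the stronger director compared with OMe, and the aryllithium should add once to the Weinreb amide (Weinreb ketone synthesis) through chelated hemiaminal 10, which releases the enone only on quench and leaves both E alkenes untouched.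

Step 5
Reactants: 11 (2E)-1-{3-[(2E)-3,7-dimethylocta-2,6-dien-1-yl]-4-methoxy-2-(methoxymethoxy)phenyl}-3-[4-(methoxymethoxy)phenyl]prop-2-en-1-one
Product: 13 xanthoangelol F, via mono-MOM chalcone 12 (not isolated)
Conditions: HCl (1.25 M in MeOH, cat.), MeOH, 0 °C → rt, close monitoring
Reagents that add atoms: none
Why: Acid-catalysed acetal methanolysis (MOM cleavage) is expected to remove first the MOM group ortho to the carbonyl (giving 12) and then the B-ring MOM group, while dilute acid at low temperature should spare the trisubstituted alkenes and the 2′-hydroxychalcone, which is held open by its O–H···O=C hydrogen bond.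

Compound list
1 | 3-methoxyphenol | COc1cccc(O)c1 | starting material
2 | 1-methoxy-3-(methoxymethoxy)benzene | COCOc1cccc(OC)c1 | intermediate
3 | geranyl bromide, (2E)-1-bromo-3,7-dimethylocta-2,6-diene | BrC/C=C(\C)CCC=C(C)C | starting material
4 | [2-methoxy-6-(methoxymethoxy)phenyl]lithium | [Li]c1c(OC)cccc1OCOC | intermediate
5 | 2-[(2E)-3,7-dimethylocta-2,6-dien-1-yl]-1-methoxy-3-(methoxymethoxy)benzene | COCOc1cccc(OC)c1C/C=C(\C)CCC=C(C)C | intermediate
6 | 4-(methoxymethoxy)benzaldehyde | COCOc1ccc(C=O)cc1 | starting material
7 | N-methoxy-N-methyl-2-(triphenyl-λ5-phosphanylidene)acetamide | CON(C)C(=O)C=P(c1ccccc1)(c1ccccc1)c1ccccc1 | starting material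
8 | (2E)-N-methoxy-3-[4-(methoxymethoxy)phenyl]-N-methylprop-2-enamide | COCOc1ccc(/C=C/C(=O)N(C)OC)cc1 | intermediate
9 | {3-[(2E)-3,7-dimethylocta-2,6-dien-1-yl]-4-methoxy-2-(methoxymethoxy)phenyl}lithium | [Li]c1ccc(OC)c(C/C=C(\C)CCC=C(C)C)c1OCOC | intermediate
10 | lithium hemiaminal (tetrahedral adduct of 9 and 8, racemic at the new carbon) | [Li]OC(/C=C/c1ccc(OCOC)cc1)(N(C)OC)c1ccc(OC)c(C/C=C(\C)CCC=C(C)C)c1OCOC | intermediate
11 | (2E)-1-{3-[(2E)-3,7-dimethylocta-2,6-dien-1-yl]-4-methoxy-2-(methoxymethoxy)phenyl}-3-[4-(methoxymethoxy)phenyl]prop-2-en-1-one | COCOc1ccc(/C=C/C(=O)c2ccc(OC)c(C/C=C(\C)CCC=C(C)C)c2OCOC)cc1 | intermediate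
12 | (2E)-1-{3-[(2E)-3,7-dimethylocta-2,6-dien-1-yl]-2-hydroxy-4-methoxyphenyl}-3-[4-(methoxymethoxy)phenyl]prop-2-en-1-one | COCOc1ccc(/C=C/C(=O)c2ccc(OC)c(C/C=C(\C)CCC=C(C)C)c2O)cc1 | intermediate
13 | xanthoangelol F, (2E)-1-{3-[(2E)-3,7-dimethylocta-2,6-dien-1-yl]-2-hydroxy-4-methoxyphenyl}-3-(4-hydroxyphenyl)prop-2-en-1-one | COc1ccc(C(=O)/C=C/c2ccc(O)cc2)c(O)c1C/C=C(\C)CCC=C(C)C | target

Total step count: 5. Longest linear sequence: 4 steps (steps 1, 2, 4, 5); step 3 is a one-step side branch.

Steps most likely to fail

Step 2. The aryl nucleophile may attack the γ carbon of the allylic bromide (SN2′), giving the branched tertiary isomer, and the bromide may undergo Wurtz-type self-coupling. The fallback reverses the polarity of the two partners and sets out from 2 and 3. Aryllithium 4, made as before, is quenched with I2 at −78 °C to give 2-iodo-1-methoxy-3-(methoxymethoxy)benzene F1. Bromide 3 is treated with Bu3SnLi in THF at −78 °C to give tributyl[(2E)-3,7-dimethylocta-2,6-dien-1-yl]stannane F2. A Stille coupling of F1 with F2 (Pd2(dba)3, AsPh3, DMF, 60–80 °C) should join the aryl carbon to the less hindered allyl terminus, and the fallback comes back to the route at 5.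

Step 4. Conjugate (1,4) addition of the aryllithium to the enamide, or early collapse of the hemiaminal with over-addition, may erode the acyl transfer. The fallback sets out from 5 and 8. Amide 8 is reduced with DIBAL-H (THF, −78 °C) to (2E)-3-[4-(methoxymethoxy)phenyl]prop-2-enal F3. Aryllithium 9, generated from 5 as before, adds 1,2 to this aldehyde to give racemic (2E)-1-{3-[(2E)-3,7-dimethylocta-2,6-dien-1-yl]-4-methoxy-2-(methoxymethoxy)phenyl}-3-[4-(methoxymethoxy)phenyl]prop-2-en-1-ol F4. Oxidation of the doubly activated alcohol with MnO2 (CH2Cl2, rt) comes back to the route at 11.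

Step 5. Under acid, the freed 2′-OH may add to the C2″=C3″ alkene (chroman formation) or close onto the enone (flavanone formation) before the slower B-ring MOM ether has been cleaved. The fallback makes the last step base-mediated and sets out from 5. Aryllithium 9 is acylated with N-methoxy-N-methylacetamide (CC(=O)N(C)OC) to give 1-{3-[(2E)-3,7-dimethylocta-2,6-dien-1-yl]-4-methoxy-2-(methoxymethoxy)phenyl}ethan-1-one F5. Its single, carbonyl-activated MOM ether is removed under very mild acid (PPTS, MeOH, rt) to give 1-{3-[(2E)-3,7-dimethylocta-2,6-dien-1-yl]-2-hydroxy-4-methoxyphenyl}ethan-1-one F6. Claisen–Schmidt condensation of F6 with purchased 4-hydroxybenzaldehyde (O=Cc1ccc(O)cc1; KOH, EtOH/H2O, rt → 50 °C, then cold neutralisation) comes back to the route at 13.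

Further compounds
F1 | step 2 | 2-iodo-1-methoxy-3-(methoxymethoxy)benzene | COCOc1cccc(OC)c1I
F2 | step 2 | tributyl[(2E)-3,7-dimethylocta-2,6-dien-1-yl]stannane | CCCC[Sn](CCCC)(CCCC)C/C=C(\C)CCC=C(C)C
F3 | step 4 | (2E)-3-[4-(methoxymethoxy)phenyl]prop-2-enal | COCOc1ccc(/C=C/C=O)cc1
F4 | step 4 | (2E)-1-{3-[(2E)-3,7-dimethylocta-2,6-dien-1-yl]-4-methoxy-2-(methoxymethoxy)phenyl}-3-[4-(methoxymethoxy)phenyl]prop-2-en-1-ol (racemic) | COCOc1ccc(/C=C/C(O)c2ccc(OC)c(C/C=C(\C)CCC=C(C)C)c2OCOC)cc1
F5 | step 5 | 1-{3-[(2E)-3,7-dimethylocta-2,6-dien-1-yl]-4-methoxy-2-(methoxymethoxy)phenyl}ethan-1-one | CC(=O)c1ccc(OC)c(C/C=C(\C)CCC=C(C)C)c1OCOC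
F6 | step 5 | 1-{3-[(2E)-3,7-dimethylocta-2,6-dien-1-yl]-2-hydroxy-4-methoxyphenyl}ethan-1-one | CC(=O)c1ccc(OC)c(C/C=C(\C)CCC=C(C)C)c1O
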